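**Plan**
- Retrosynthesis: one cut at the C2–C1' bond gives the fully oxygenated A/C bicycle 3,5-dihydroxy-7,8-dimethoxychromone and a 3,4,5-trimethoxyphenyl radical (from its diazonium salt). The chromone is then cut at C3–O (epoxidation of C2=C3), at C2 (one-carbon annulation) and at the aryl–acyl bond (Friedel–Crafts).
- Forward: ring A is bought as 1,2,3,5-tetramethoxybenzene; acylation with ortho-demethylation sets the 5,7,8 pattern; DMF-DMA closes pyranone ring C; DMDO oxygenates C3; AlCl3 frees the 5-OH; ring B is joined last, with no protecting groups.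
- Enabling feature: the enol O1–C2(H)=C3(OH)–C4=O of ring C. C2 carries the only C–H of that ring, and an aryl radical adding there leaves a C3 radical held between the C3 hydroxyl and the C4 carbonyl (a protonated semidione). One-electron oxidation and re-enolisation return the aromatic 3-hydroxy-4-pyranone.
- Stereochemistry: none to set; the sp3 centres that appear in passing (epoxide, dione tautomer) are racemic and are erased.

Key step: step 6

Remark on the chemistry: the target has no stereocentre, axis or stereogenic double bond, so "single enantiomer" imposes no stereocontrol; 1,2,3,5-tetramethoxybenzene and 3,4,5-trimethoxyaniline are taken as purchasable.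

**Route**

Step 1
Reactants: 1 1,2,3,5-tetramethoxybenzene
Product: 2 1-(2-hydroxy-3,4,6-trimethoxyphenyl)ethan-1-one
Conditions: AcCl, AlCl3 (excess), Et2O, 0 °C → rt; aq. HCl work-up
Reagents that add atoms: acetyl chloride, CC(=O)Cl
Why: Friedel–Crafts acylation at one of the two equivalent free positions of the electron-rich arene, followed in the same pot by AlCl3-mediated cleavage of the ortho methoxy group that is flanked on both sides and held in the carbonyl–aluminium chelate, should give the 2'-phenol next to the 3'-methoxy group.

Step 2
Reactants: 2 1-(2-hydroxy-3,4,6-trimethoxyphenyl)ethan-1-one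
Product: 4 5,7,8-trimethoxy-4H-chromen-4-one, via enaminone 3 (not isolated)
Conditions: DMF-DMA, toluene, 100 °C; concentrate; then conc. HCl, CH2Cl2, rt
Reagents that add atoms: N,N-dimethylformamide dimethyl acetal, COC(OC)N(C)C
Why: Condensation of the methyl ketone with DMF-DMA gives the enaminone, and acid-promoted addition of the phenol oxygen to the β-carbon with loss of dimethylamine closes ring C (enaminone chromone synthesis).

Step 3
Reactants: 4 5,7,8-trimethoxy-4H-chromen-4-one
Product: 6 3-hydroxy-5,7,8-trimethoxy-4H-chromen-4-one, via cis-2,3-epoxychromanone 5 (not isolated)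
Conditions: DMDO (acetone solution), CH2Cl2, 0 °C → rt, dark; evaporate excess oxidant; then p-TsOH·H2O (cat.), CH2Cl2, rt
Reagents that add atoms: dimethyldioxirane, CC1(C)OO1
Why: Dimethyldioxirane epoxidation of the chromone C2=C3 bond under neutral conditions, then acid opening of the epoxy acetal at C2 (oxocarbenium stabilised by O1) with loss of H3, should give the 3-hydroxychromone as in the DMDO route from flavones to flavonols, the forced cis fusion of the racemic epoxide being lost again.

Step 4
Reactants: 6 3-hydroxy-5,7,8-trimethoxy-4H-chromen-4-one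
Product: 7 3,5-dihydroxy-7,8-dimethoxy-4H-chromen-4-one
Conditions: AlCl3 (excess), MeCN, 50 °C; then 2 M aq. HCl, 50 °C
Reagents that add atoms: none
Why: Chelation-controlled demethylation, in which aluminium bound at the C4 carbonyl activates only the peri 5-methoxy group toward chloride attack on its methyl, should leave the 7- and 8-methoxy groups, and the step is placed before ring B arrives so that the Lewis-acid-labile central methoxy group of a 3,4,5-trimethoxyphenyl ring is never exposed.

Step 5
Reactants: 8 3,4,5-trimethoxyaniline
Product: 9 3,4,5-trimethoxybenzenediazonium tetrafluoroborate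
Conditions: NaNO2, 48% aq. HBF4, H2O, 0 °C; precipitate with Et2O, dry and store cold in the dark
Reagents that add atoms: sodium nitrite, [Na+].[O-]N=O; tetrafluoroboric acid, [H+].F[B-](F)(F)F
Why: Standard diazotisation of an aniline, with isolation of the diazonium ion as its sparingly soluble tetrafluoroborate.

Step 6
Reactants: 7 3,5-dihydroxy-7,8-dimethoxy-4H-chromen-4-one; 9 3,4,5-trimethoxybenzenediazonium tetrafluoroborate
Product: 11 3,5-dihydroxy-7,8-dimethoxy-2-(3,4,5-trimethoxyphenyl)-4H-chromen-4-one (target), via chromane-3,4-dione tautomer 10 (not isolated)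
Conditions: 9 (2.5 equiv, added in portions), eosin Y (2 mol %), degassed DMSO, no base, green LEDs (ca. 530 nm), 20 °C, Ar
Reagents that add atoms: none
Why: Proposed new method: photoexcited eosin Y should transfer one electron to 9, the 3,4,5-trimethoxyphenyl radical formed on loss of N2 should add to C2 of the enol C2=C3(OH) of 7, and the resulting C3 radical (a protonated semidione, stabilised by the C3 hydroxyl and the C4 carbonyl) should be oxidised by a further diazonium ion or by the eosin radical cation to the 3,4-dione 10, which re-enolises to the flavonol and so restores the 4-pyranone. The closest known reaction types are the photoredox Meerwein C–H arylation of enol acetates and electron-rich heteroarenes with arenediazonium salts and the radical arylation of the cyclic enol 2-hydroxy-1,4-naphthoquinone; a free 3-hydroxy-4-pyranone enol is assumed not to have been used in this way. No ring is closed and no stereocentre survives, since the sp3 C2 of 10 is planarised by the tautomerisation. The step needs C2 selectivity over the A-ring C6–H and over O-arylation, and radical C–C bond formation in preference to ionic azo coupling: C2 is the only olefinic C–H and the only site whose adduct radical is captodative, aryl radicals add to such alkenes faster than to benzenoid rings, and the base-free medium, which turns acidic as HBF4 is released, keeps the enolate and phenolate concentrations low. Green light should be absorbed essentially by the dye alone, which spares the photolabile flavonol, and oxygen is excluded so that neither the aryl radical nor the semidione radical is trapped.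

**Compound list**
1 | 1,2,3,5-tetramethoxybenzene | COc1cc(OC)c(OC)c(OC)c1 | starting material
2 | 1-(2-hydroxy-3,4,6-trimethoxyphenyl)ethan-1-one | CC(=O)c1c(O)c(OC)c(OC)cc1OC | intermediate
3 | (E)-3-(dimethylamino)-1-(2-hydroxy-3,4,6-trimethoxyphenyl)prop-2-en-1-one | CN(C)/C=C/C(=O)c1c(O)c(OC)c(OC)cc1OC | intermediate (not isolated)
4 | 5,7,8-trimethoxy-4H-chromen-4-one | O=c1ccoc2c(OC)c(OC)cc(OC)c12 | intermediate
5 | rac-cis-2,3-epoxy-5,7,8-trimethoxychroman-4-one (racemate, one enantiomer drawn) | O=C1[C@@H]2O[C@@H]2Oc2c(OC)c(OC)cc(OC)c12 | intermediate (not isolated)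
6 | 3-hydroxy-5,7,8-trimethoxy-4H-chromen-4-one | O=c1c(O)coc2c(OC)c(OC)cc(OC)c12 | intermediate
7 | 3,5-dihydroxy-7,8-dimethoxy-4H-chromen-4-one | O=c1c(O)coc2c(OC)c(OC)cc(O)c12 | intermediate
8 | 3,4,5-trimethoxyaniline | COc1cc(N)cc(OC)c1OC | starting material
9 | 3,4,5-trimethoxybenzenediazonium tetrafluoroborate | COc1cc([N+]#N)cc(OC)c1OC.F[B-](F)(F)F | intermediate
10 | rac-5-hydroxy-7,8-dimethoxy-2-(3,4,5-trimethoxyphenyl)chromane-3,4-dione (keto tautomer; racemate, one enantiomer drawn) | COc1cc([C@H]2Oc3c(OC)c(OC)cc(O)c3C(=O)C2=O)cc(OC)c1OC | intermediate (not isolated)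
11 | 3,5-dihydroxy-7,8-dimethoxy-2-(3,4,5-trimethoxyphenyl)-4H-chromen-4-one (achiral) | COc1cc(-c2oc3c(OC)c(OC)cc(O)c3c(=O)c2O)cc(OC)c1OC | target

**Step count**
Total steps: 6. Longest linear sequence: 5 (steps 1, 2, 3, 4 and 6); step 5 is a one-step side branch.

**Steps most likely to fail, with fallbacks**

Step 6 (proposed new method). Ionic azo coupling at C2 of the enol or at C6 of ring A may overtake the radical chain, the aryl radical may abstract hydrogen before it adds, or the flavonol may be degraded photo-oxidatively. The fallback makes the C2–aryl bond by two-electron palladium chemistry before C3 is oxygenated, using only known reaction types. It sets out from 4: Pd(II)-catalysed oxidative Heck-type C2–H arylation with commercial 3,4,5-trimethoxyphenylboronic acid (Pd(TFA)2 cat., O2 as terminal oxidant, DMSO, 80–100 °C), a known route from chromones to flavones, should give 5,7,8-trimethoxy-2-(3,4,5-trimethoxyphenyl)-4H-chromen-4-one F1. DMDO epoxidation as in step 3 would lead to rac-cis-2,3-epoxy-5,7,8-trimethoxy-2-(3,4,5-trimethoxyphenyl)chroman-4-one F2, which would be opened without isolation by catalytic TsOH to 3-hydroxy-5,7,8-trimethoxy-2-(3,4,5-trimethoxyphenyl)-4H-chromen-4-one F3. AlCl3 in MeCN as in step 4 would then remove the 5-O-methyl group, and the fallback comes back to the route at 11.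

Step 3. Oxygen transfer to the electron-poor C2=C3 bond may be slow enough for oxidation of the electron-rich ring A to compete, and the epoxy acetal may be opened hydrolytically and the ring cleaved before it rearranges. The fallback brings the C3 oxygen in with the acyl unit instead of by oxidation. It sets out from 1: Friedel–Crafts acylation with methoxyacetyl chloride (AlCl3, Et2O), with the same ortho-demethylation as in step 1, should give 1-(2-hydroxy-3,4,6-trimethoxyphenyl)-2-methoxyethan-1-one F4. DMF-DMA would convert it into (Z)-3-(dimethylamino)-1-(2-hydroxy-3,4,6-trimethoxyphenyl)-2-methoxyprop-2-en-1-one F5, which would be cyclised with HCl without isolation to 3,5,7,8-tetramethoxy-4H-chromen-4-one F6. Chelation-controlled removal of the 3- and 5-O-methyl groups, both of which flank the C4 carbonyl (AlBr3, MeCN, 0 °C → rt, then dilute HCl), would bring the fallback back to the route at 7.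

Step 4. The flanked 8-O-methyl group may be lost along with the 5-O-methyl group, or the cleavage may stall because the aluminium is sequestered at the 3-hydroxy-4-keto site. The fallback frees the 5-OH before the 3-OH exists and masks it for the oxidation. It sets out from 4: BCl3 (CH2Cl2, −78 → 0 °C), acting through the simple peri chelate, should give 5-hydroxy-7,8-dimethoxy-4H-chromen-4-one F7, and acetylation (Ac2O, pyridine, DMAP) would give 7,8-dimethoxy-4-oxo-4H-chromen-5-yl acetate F8. DMDO would lead to rac-cis-2,3-epoxy-7,8-dimethoxy-4-oxochroman-5-yl acetate F9, opened without isolation by catalytic TsOH to 3-hydroxy-7,8-dimethoxy-4-oxo-4H-chromen-5-yl acetate F10. Acid methanolysis of the aryl acetate (HCl in MeOH, rt) would bring the fallback back to the route at 7.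

**Further compounds**
F1 | step 6 | 5,7,8-trimethoxy-2-(3,4,5-trimethoxyphenyl)-4H-chromen-4-one | COc1cc(-c2cc(=O)c3c(OC)cc(OC)c(OC)c3o2)cc(OC)c1OC
F2 | step 6 | rac-cis-2,3-epoxy-5,7,8-trimethoxy-2-(3,4,5-trimethoxyphenyl)chroman-4-one (racemate, one enantiomer drawn) | O=C1[C@@H]2O[C@]2(c2cc(OC)c(OC)c(OC)c2)Oc2c(OC)c(OC)cc(OC)c12
F3 | step 6 | 3-hydroxy-5,7,8-trimethoxy-2-(3,4,5-trimethoxyphenyl)-4H-chromen-4-one | COc1cc(-c2oc3c(OC)c(OC)cc(OC)c3c(=O)c2O)cc(OC)c1OC
F4 | step 3 | 1-(2-hydroxy-3,4,6-trimethoxyphenyl)-2-methoxyethan-1-one | COCC(=O)c1c(O)c(OC)c(OC)cc1OC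
F5 | step 3 | (Z)-3-(dimethylamino)-1-(2-hydroxy-3,4,6-trimethoxyphenyl)-2-methoxyprop-2-en-1-one | CN(C)/C=C(\OC)C(=O)c1c(O)c(OC)c(OC)cc1OC
F6 | step 3 | 3,5,7,8-tetramethoxy-4H-chromen-4-one | COc1coc2c(OC)c(OC)cc(OC)c2c1=O
F7 | step 4 | 5-hydroxy-7,8-dimethoxy-4H-chromen-4-one | O=c1ccoc2c(OC)c(OC)cc(O)c12
F8 | step 4 | 7,8-dimethoxy-4-oxo-4H-chromen-5-yl acetate | CC(=O)Oc1cc(OC)c(OC)c2occc(=O)c12
F9 | step 4 | rac-cis-2,3-epoxy-7,8-dimethoxy-4-oxochroman-5-yl acetate (racemate, one enantiomer drawn) | O=C1[C@@H]2O[C@@H]2Oc2c(OC)c(OC)cc(OC(C)=O)c12
F10 | step 4 | 3-hydroxy-7,8-dimethoxy-4-oxo-4H-chromen-5-yl acetate | CC(=O)Oc1cc(OC)c(OC)c2occ(O)c(=O)c12
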